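The quinone ring is numbered Q1 (C-OMe), Q2 (C-indole A), Q3 (C=O), Q4 (C-OMe), Q5 (C-indole B, 7-prenylated), Q6 (C=O). The key step exploits two features: the indoles sit para (Q2, Q5), and the oxygenated carbon Q6 separates Q5 from Q1. The ring is therefore cut into three pieces. Q3-Q2-Q1 is an alkenyl(methoxy)carbene ligand on zerovalent chromium carrying N-TIPS indole A. Q4-Q5 is an N-Boc 3-ethynyl-7-prenylindole. Q6 is a CO ligand. One Dötz benzannulation forms Q3-Q4, Q5-Q6 and Q6-Q1 and delivers the central ring as a 4-methoxyphenol. Oxidation to the quinone, twofold oxidative methoxylation at Q1 and Q4, and deprotection complete the target.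

Key step: step 9

Remark: the target holds no stereocentre and no stereogenic double bond. Carbonyl ligands on chromium are drawn as Cr=C=O in every SMILES, and the arene-Cr(CO)3 complex is drawn as two dot-joined parts.

Step 1
Reactants: 1 3-acetylindole
Product: 2 3-acetyl-1-(triisopropylsilyl)indole
Conditions: NaH, THF, 0 °C; TIPSCl, 0 °C to rt
Reagents that add atoms: triisopropylsilyl chloride (TIPSCl), CC(C)[Si](Cl)(C(C)C)C(C)C
Why: N-silylation of the deprotonated 3-acylindole keeps the ring aromatic (so nitrogen, not oxygen, is silylated) and installs a group that tolerates alkyllithiums and screens C2 from lithiation.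

Step 2
Reactants: 2 3-acetyl-1-(triisopropylsilyl)indole
Product: 3 (E)-2,4,6-triisopropylbenzenesulfonylhydrazone of 3-acetyl-1-(triisopropylsilyl)indole
Conditions: 2,4,6-triisopropylbenzenesulfonyl hydrazide, PPTS (cat.), 4 Å MS, THF, rt
Reagents that add atoms: 2,4,6-triisopropylbenzenesulfonyl hydrazide, CC(C)c1cc(C(C)C)c(S(=O)(=O)NN)c(C(C)C)c1
Why: Acid-catalysed hydrazone condensation of an aryl methyl ketone should give the E isomer, with the sulfonamide nitrogen syn to the methyl group as the later directed deprotonation needs, and the aprotic, weakly acidic medium spares the N-Si bond.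

Step 3
Reactants: 3 the trisylhydrazone; 4 chromium hexacarbonyl, Cr(CO)6
Product: 7 pentacarbonyl{methoxy[1-(1-triisopropylsilylindol-3-yl)vinyl]carbene}chromium, via vinyllithium 5 (not isolated), via lithium acylchromate 6 (not isolated)
Conditions: n-BuLi (2.1 equiv), THF, -78 °C, then 0 °C until N2 evolution ends; Cr(CO)6, THF, 0 °C to rt; solvent swap; Me3OBF4, CH2Cl2, 0 °C
Reagents that add atoms: trimethyloxonium tetrafluoroborate (Me3OBF4), C[O+](C)C.F[B-](F)(F)F; n-butyllithium, [Li]CCCC (lithium of 5 and 6 only)
Why: Shapiro reaction followed by the Fischer carbene synthesis, in which double deprotonation and loss of sulfinate and N2 give the only possible vinyllithium 5, this adds to a CO ligand of 4, and O-methylation of acylate 6 by the Meerwein salt fixes the methoxycarbene.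

Step 4
Reactants: 8 7-bromoindole; 9 prenyl bromide (1-bromo-3-methylbut-2-ene)
Product: 11 7-prenylindole, via 7-lithio-1-potassioindole 10 (not isolated)
Conditions: KH, THF, 0 °C; t-BuLi (2.1 equiv), -78 °C; 9 (1.0 equiv), -78 °C to rt; H2O
Reagents that add atoms: potassium hydride, [K+].[H-]; tert-butyllithium, [Li]C(C)(C)C (metals of intermediate 10 only)
Why: Halogen-lithium exchange on the N-metalated bromoindole gives a C7 aryllithium far more nucleophilic than the indolide nitrogen, and its SN2 alkylation at the unhindered CH2 of 9 should give the linear prenyl group.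

Step 5
Reactants: 11 7-prenylindole
Product: 12 3-iodo-7-prenylindole
Conditions: I2 (1.0 equiv), KOH, DMF, rt; used at once
Reagents that add atoms: iodine, II
Why: Electrophilic aromatic iodination of the indolide at C3, its most nucleophilic carbon, outruns any reaction of iodine with the trisubstituted alkene.

Step 6
Reactants: 12 3-iodo-7-prenylindole
Product: 13 1-Boc-3-iodo-7-prenylindole (tert-butyl 3-iodo-7-(3-methylbut-2-enyl)indole-1-carboxylate)
Conditions: Boc2O, DMAP (cat.), CH2Cl2, rt
Reagents that add atoms: di-tert-butyl dicarbonate (Boc2O), CC(C)(C)OC(=O)OC(=O)OC(C)(C)C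
Why: DMAP-catalysed N-acylation (carbamate protection) stabilises the sensitive 3-iodoindole and lowers the donor strength of the ring for the coupling and the benzannulation.

Step 7
Reactants: 13 1-Boc-3-iodo-7-prenylindole; 14 trimethylsilylacetylene
Product: 15 1-Boc-7-prenyl-3-(trimethylsilylethynyl)indole
Conditions: PdCl2(PPh3)2 (cat.), CuI (cat.), Et3N, THF, rt
Reagents that add atoms: none
Why: Sonogashira coupling of an N-acyl 3-iodoindole proceeds at room temperature, where neither the Boc group nor the prenyl alkene reacts.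

Step 8
Reactants: 15 1-Boc-7-prenyl-3-(trimethylsilylethynyl)indole
Product: 16 1-Boc-3-ethynyl-7-prenylindole
Conditions: Bu4NF, AcOH, THF, 0 °C
Reagents that add atoms: none
Why: Fluoride-induced protodesilylation of an alkynylsilane is fast at 0 °C, and the acetic acid buffer keeps the medium from attacking the indole carbamate.

Step 9
Reactants: 7 the carbene complex; 16 1-Boc-3-ethynyl-7-prenylindole
Product: 18 4-methoxy-2-(1-Boc-7-prenylindol-3-yl)-5-(1-TIPS-indol-3-yl)phenol, via tricarbonylchromium arene complex 17 (not isolated)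
Conditions: 7 (1.2 equiv), THF (0.05 M, degassed), Ar, 50 °C; then air, Et2O, rt
Reagents that add atoms: none
Why: Dötz benzannulation: heat expels one cis CO from 7, alkyne 16 binds and inserts into the Cr=C bond (forming Q3-Q4) to give an η1,η3-vinylcarbene, and migration of a CO ligand to the new carbene carbon (forming Q5-Q6) gives a chromium-bound dienylketene. The single new ring, the carbocycle Q1-Q6, closes by six-electron electrocyclisation of that dienylketene, ketene carbon Q6 bonding to the former =CH2 carbon Q1, and the cyclohexadienone enolises to the phenol, held first as Cr(CO)3 complex 17 and freed by air. The closest known reaction type is this very one, the benzannulation of alkenyl(alkoxy)carbene complexes of zerovalent chromium with terminal alkynes, the partner pair least prone to five-membered-ring or cyclobutenone by-paths. No stereocentre is created. The one selectivity needed is the direction of alkyne insertion, and the size difference between H and indolyl in 16 secures it: the position next to Q3 in the vinylcarbene lies against a CO ligand and accepts only hydrogen, so the indolyl-bearing carbon becomes Q5, beside Q6 and para to indole A. Boc damps the enamine character of the alkyne, TIPS screens C2 of indole A, closure through the indole C2=C3 bond of 7 would need a seven-membered ring and cannot compete, and the remote, unactivated prenyl alkene is not a carbene acceptor under these conditions.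

Step 10
Reactants: 18 the 4-methoxyphenol
Product: 19 2-(1-Boc-7-prenylindol-3-yl)-5-(1-TIPS-indol-3-yl)-1,4-benzoquinone
Conditions: PhI(OAc)2, MeCN-H2O (4:1), 0 °C
Reagents that add atoms: water, O
Why: Oxidative demethylation of a 4-methoxyphenol by the trivalent iodine reagent, in which water attacks the methoxy-bearing carbon Q3 of the activated phenol and the hemiketal loses methanol, while the N-Boc and N-TIPS groups hold both indoles back from oxidative coupling with the phenol oxygen.

Step 11
Reactants: 19 the 2,5-bis(indolyl)benzoquinone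
Product: 20 2,5-dimethoxy-3-(7-prenyl-1H-indol-3-yl)-6-(1-TIPS-indol-3-yl)-1,4-benzoquinone
Conditions: NaOMe (excess), MeOH-THF, 3 Å MS, dry air, 0 °C to rt; pH 7 buffer
Reagents that add atoms: sodium methoxide, [Na+].[O-]C
Why: Oxidative nucleophilic addition to a quinone (oxa-Michael addition of methoxide, enolisation, aerobic reoxidation) can be productive only at the C-H carbons Q1 and Q4, the first methoxy group deactivates only the carbonyl it is conjugated with so the second addition follows the familiar 2,5-dialkoxylation pattern of benzoquinones, and methoxide also cleaves the activated indole carbamate by transesterification.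

Step 12
Reactants: 20 the N-TIPS dimethoxyquinone
Product: 21 2,5-dimethoxy-3-(1H-indol-3-yl)-6-(7-prenyl-1H-indol-3-yl)-1,4-benzoquinone (target CNP0256613.0)
Conditions: Bu4NF, AcOH, THF, 0 °C
Reagents that add atoms: none
Why: Fluoride-mediated N-desilylation is fast at 0 °C, and the acetic acid buffer protonates the indolide and shields the vinylogous ester groups of the quinone from hydroxide.

Compound list
1 | 3-acetylindole | CC(=O)c1c[nH]c2ccccc12 | starting material
2 | 3-acetyl-1-(triisopropylsilyl)indole | CC(=O)c1cn([Si](C(C)C)(C(C)C)C(C)C)c2ccccc12 | intermediate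
3 | (E)-2,4,6-triisopropylbenzenesulfonylhydrazone of 2 | C/C(=N\NS(=O)(=O)c1c(C(C)C)cc(C(C)C)cc1C(C)C)c1cn([Si](C(C)C)(C(C)C)C(C)C)c2ccccc12 | intermediate
4 | chromium hexacarbonyl, Cr(CO)6 | O=C=[Cr](=C=O)(=C=O)(=C=O)(=C=O)=C=O | starting material
5 | 1-[1-(triisopropylsilyl)indol-3-yl]vinyllithium | [Li]C(=C)c1cn([Si](C(C)C)(C(C)C)C(C)C)c2ccccc12 | intermediate
6 | lithium pentacarbonyl acylchromate from 5 and Cr(CO)6 | [Li+].[O-]C(C(=C)c1cn([Si](C(C)C)(C(C)C)C(C)C)c2ccccc12)=[Cr](=C=O)(=C=O)(=C=O)(=C=O)=C=O | intermediate
7 | pentacarbonyl{methoxy[1-(1-triisopropylsilylindol-3-yl)vinyl]carbene}chromium | COC(C(=C)c1cn([Si](C(C)C)(C(C)C)C(C)C)c2ccccc12)=[Cr](=C=O)(=C=O)(=C=O)(=C=O)=C=O | intermediate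
8 | 7-bromoindole | Brc1cccc2cc[nH]c12 | starting material
9 | prenyl bromide (1-bromo-3-methylbut-2-ene) | CC(C)=CCBr | starting material
10 | 7-lithio-1-potassioindole | [Li]c1cccc2ccn([K])c12 | intermediate
11 | 7-prenylindole | CC(C)=CCc1cccc2cc[nH]c12 | intermediate
12 | 3-iodo-7-prenylindole | CC(C)=CCc1cccc2c(I)c[nH]c12 | intermediate
13 | 1-Boc-3-iodo-7-prenylindole | CC(C)=CCc1cccc2c(I)cn(C(=O)OC(C)(C)C)c12 | intermediate
14 | trimethylsilylacetylene | C#C[Si](C)(C)C | starting material
15 | 1-Boc-7-prenyl-3-(trimethylsilylethynyl)indole | CC(C)=CCc1cccc2c(C#C[Si](C)(C)C)cn(C(=O)OC(C)(C)C)c12 | intermediate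
16 | 1-Boc-3-ethynyl-7-prenylindole | C#Cc1cn(C(=O)OC(C)(C)C)c2c(CC=C(C)C)cccc12 | intermediate
17 | tricarbonyl(η6-arene)chromium complex of phenol 18, chromium on the new ring | COc1cc(c2cn(C(=O)OC(C)(C)C)c3c(CC=C(C)C)cccc23)c(O)cc1c1cn([Si](C(C)C)(C(C)C)C(C)C)c2ccccc12.O=C=[Cr](=C=O)=C=O | intermediate
18 | 4-methoxy-2-(1-Boc-7-prenylindol-3-yl)-5-(1-TIPS-indol-3-yl)phenol | COc1cc(c2cn(C(=O)OC(C)(C)C)c3c(CC=C(C)C)cccc23)c(O)cc1c1cn([Si](C(C)C)(C(C)C)C(C)C)c2ccccc12 | intermediate
19 | 2-(1-Boc-7-prenylindol-3-yl)-5-(1-TIPS-indol-3-yl)-1,4-benzoquinone | O=C1C=C(c2cn([Si](C(C)C)(C(C)C)C(C)C)c3ccccc23)C(=O)C=C1c1cn(C(=O)OC(C)(C)C)c2c(CC=C(C)C)cccc12 | intermediate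
20 | 2,5-dimethoxy-3-(7-prenyl-1H-indol-3-yl)-6-(1-TIPS-indol-3-yl)-1,4-benzoquinone | COC1=C(c2cn([Si](C(C)C)(C(C)C)C(C)C)c3ccccc23)C(=O)C(OC)=C(c2c[nH]c3c(CC=C(C)C)cccc23)C1=O | intermediate
21 | 2,5-dimethoxy-3-(1H-indol-3-yl)-6-(7-prenyl-1H-indol-3-yl)-1,4-benzoquinone | COC1=C(c2c[nH]c3ccccc23)C(=O)C(OC)=C(c2c[nH]c3c(CC=C(C)C)cccc23)C1=O | target

Total step count: 12.
Longest linear sequence: 9 steps (steps 4 to 12, from 7-bromoindole). The carbene branch contributes 3 steps before the union.

Steps most likely to fail

1. Step 9.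
- Risk: CO insertion may be slow, diverting the vinylcarbene to five-membered-ring closure. A second alkyne may be taken up or the alkyne may oligomerise. The carbene complex may decay thermally or undergo self-cycloaddition before it meets the alkyne.
- Fallback: it sets out from 11 and buys the central ring instead of building it.
- Commercial indole is added to commercial 2,5-dichloro-1,4-benzoquinone with HCl in THF, giving 2,5-dichloro-3-(1H-indol-3-yl)benzene-1,4-diol F1.
- DDQ oxidises this to 2,5-dichloro-3-(1H-indol-3-yl)-1,4-benzoquinone F2.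
- Compound 11 is then added to the one remaining C-H carbon of F2 in acetic acid, giving 2,5-dichloro-3-(1H-indol-3-yl)-6-(7-prenyl-1H-indol-3-yl)benzene-1,4-diol F3.
- DDQ takes this to 2,5-dichloro-3-(1H-indol-3-yl)-6-(7-prenyl-1H-indol-3-yl)-1,4-benzoquinone F4.
- NaOMe in MeOH replaces both chlorides by addition-elimination, and the sequence comes back to the route at 21.

2. Step 11.
- Risk: hydroxide or hydroperoxide generated during reoxidation may compete with methoxide. The second addition may slow once the deprotected indole is partly ionised. The indolide may autoxidise. Early loss of the silyl group is harmless, since it only anticipates step 12.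
- Fallback: it sets out from 19 and puts the oxygen in with a peroxide, so no aerobic turnover is needed.
- Weitz-Scheffer epoxidation with t-BuOOH and DBU in CH2Cl2 at 0 °C gives the bis-epoxide of 19 F5. It is a racemic mixture of syn and anti diastereomers whose configuration is erased in the next operation.
- NaOMe in MeOH at 0 °C under argon removes each epoxide C-H next to a carbonyl, opens both rings by E1cB elimination and cleaves the Boc group. This gives 2,5-dihydroxy-3-(7-prenyl-1H-indol-3-yl)-6-(1-TIPS-indol-3-yl)-1,4-benzoquinone F6.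
- Me3SiCHN2 in toluene-MeOH methylates only the acidic enol hydroxyls, and the sequence comes back to the route at 20.

3. Step 3.
- Risk: the hydrazone dianion may fragment incompletely. The vinyllithium may be quenched by proton transfer. The sulfinate may consume the methylating agent. Upstream, the deactivated ketone may condense sluggishly in step 2.
- Fallback: it sets out from 2 and by-passes the hydrazone altogether.
- Kinetic enolisation with KHMDS and trapping with PhNTf2 in THF at -78 °C gives 1-(1-triisopropylsilylindol-3-yl)vinyl trifluoromethanesulfonate F7.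
- Stille-type stannylation with (Me3Sn)2, Pd(PPh3)4 and LiCl in THF at 60 °C gives trimethyl[1-(1-triisopropylsilylindol-3-yl)vinyl]stannane F8.
- Tin-lithium exchange with MeLi in THF at -78 °C delivers a clean solution of the vinyllithium, and the sequence comes back to the route at 5.

Further compounds
F1 | step 9 | 2,5-dichloro-3-(1H-indol-3-yl)benzene-1,4-diol | Oc1cc(Cl)c(O)c(c2c[nH]c3ccccc23)c1Cl
F2 | step 9 | 2,5-dichloro-3-(1H-indol-3-yl)-1,4-benzoquinone | O=C1C=C(Cl)C(=O)C(c2c[nH]c3ccccc23)=C1Cl
F3 | step 9 | 2,5-dichloro-3-(1H-indol-3-yl)-6-(7-prenyl-1H-indol-3-yl)benzene-1,4-diol | Oc1c(c2c[nH]c3c(CC=C(C)C)cccc23)c(Cl)c(O)c(c2c[nH]c3ccccc23)c1Cl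
F4 | step 9 | 2,5-dichloro-3-(1H-indol-3-yl)-6-(7-prenyl-1H-indol-3-yl)-1,4-benzoquinone | O=C1C(c2c[nH]c3c(CC=C(C)C)cccc23)=C(Cl)C(=O)C(c2c[nH]c3ccccc23)=C1Cl
F5 | step 11 | bis-epoxide of 19 (racemic mixture of syn and anti diastereomers) | O=C1C2OC2(c2cn([Si](C(C)C)(C(C)C)C(C)C)c3ccccc23)C(=O)C2OC12c1cn(C(=O)OC(C)(C)C)c2c(CC=C(C)C)cccc12
F6 | step 11 | 2,5-dihydroxy-3-(7-prenyl-1H-indol-3-yl)-6-(1-TIPS-indol-3-yl)-1,4-benzoquinone | OC1=C(c2cn([Si](C(C)C)(C(C)C)C(C)C)c3ccccc23)C(=O)C(O)=C(c2c[nH]c3c(CC=C(C)C)cccc23)C1=O
F7 | step 3 | 1-(1-triisopropylsilylindol-3-yl)vinyl trifluoromethanesulfonate | C=C(OS(=O)(=O)C(F)(F)F)c1cn([Si](C(C)C)(C(C)C)C(C)C)c2ccccc12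
F8 | step 3 | trimethyl[1-(1-triisopropylsilylindol-3-yl)vinyl]stannane | C=C([Sn](C)(C)C)c1cn([Si](C(C)C)(C(C)C)C(C)C)c2ccccc12
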